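**Retrosynthetic overview**
1. The target is the C2-symmetric 1,2-bis(11-nordrim-8-en-9-yl)ethane. It is cut at C9 (sp2, ring B)–C11 (sp3, bridge) into a C14 11-nordrim-8-en-9-yl electrophile and a C16 2-(11-nordrim-8-en-9′-yl)ethyl nucleophile.
2. Enabling feature: in each ring B, C9 of the tetrasubstituted C8=C9 alkene lies between quaternary C10 and C8. A C9 ketone can therefore enolise only towards C8, and its enol triflate already holds that alkene. The C2 axis through the C11–C12 bond lets this one triflate serve as the electrophile and, after vinylation, as the source of the nucleophile.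
3. Key event: one-flask 9-BBN hydroboration of the 9′-vinyl diene and B-alkyl Suzuki–Miyaura coupling with the triflate. It makes the ethano bridge, the C9–C11 bond and the C30 skeleton as the last operation, in basic medium only.
4. The triflate comes from (+)-sclareolide by excision of C12 (alkoxyl-radical fragmentation), of C11 (elimination, ozonolysis) and of the C8 oxygen (SmI2), followed by enol triflation.
5. Ring order: no carbocycle is built. Rings A/B of both halves and all four stereocentres (C5, C10, C5′, C10′) are bought with sclareolide, and only its lactone ring is dismantled.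

Key step: step 8

Assumption: drimane numbering is used (C8 bears the vinylic methyl, C9 the side chain, C10 the angular methyl; C11 sits on C9, C12 on C11; primes mark the diene-derived half). Commercial (+)-sclareolide is taken as the (3aR,5aS,9aS,9bR) enantiomer, whose C5/C10 configuration (S,S) is that of both halves of the target.

**Step 1**
Reactants: 1 (+)-sclareolide
Product: 2 sclareolide lactol (C12 anomers)
Conditions: DIBAL-H, CH2Cl2, −78 °C; aq. Rochelle salt
Reagents that add atoms: none
Why: Partial reduction of a γ-lactone with DIBAL-H stops at the lactol because the tetrahedral aluminium hemiacetal survives at −78 °C until work-up; no existing stereocentre is touched and the new anomeric centre at C12 is lost in step 2.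

**Step 2**
Reactants: 2 sclareolide lactol
Product: 4 11-iododriman-8α-yl formate, via lactol hypoiodite 3 (not isolated)
Conditions: PhI(OAc)2, I2, CH2Cl2, rt, visible light
Reagents that add atoms: iodine, II
Why: Suárez alkoxyl-radical fragmentation: acetyl hypoiodite converts the lactol into hypoiodite 3, whose O–I homolysis gives an anomeric alkoxyl radical that undergoes β-scission of C11–C12 (driven by formation of the formate C=O), and the primary C11 radical is capped by iodine, C8 and C9 keeping their configuration.

**Step 3**
Reactants: 4 11-iododriman-8α-yl formate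
Product: 5 drim-9(11)-en-8α-yl formate
Conditions: AgF, pyridine, rt, dark
Reagents that add atoms: none
Why: Silver(I)-assisted E2 dehydroiodination: the only β-hydrogen of the primary iodide is C9–H, so only the exocyclic C9=C11 alkene can form, and the weakly basic medium keeps the formate, which shuts off a Grob fragmentation of a free C8 alkoxide.

**Step 4**
Reactants: 5 drim-9(11)-en-8α-yl formate
Product: 7 9-oxo-11-nordriman-8α-yl formate, via primary ozonide 6 (not isolated)
Conditions: O3, CH2Cl2, −78 °C; Me2S, −78 °C → rt
Reagents that add atoms: ozone, [O-][O+]=O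
Why: Criegee ozonolysis with reductive work-up removes C11 as formaldehyde and leaves the C9 ketone; the alkene is the only π bond that ozone can attack and the formate and the C8 centre are inert.

**Step 5**
Reactants: 7 9-oxo-11-nordriman-8α-yl formate
Product: 9 11-nordriman-9-one (C8 epimers), via samarium enolate 8 (not isolated)
Conditions: SmI2, THF/MeOH, −78 → 0 °C
Reagents that add atoms: samarium diiodide, I[Sm]I (samarium and iodine stay only in 8)
Why: Samarium diiodide reduction of an α-acyloxy ketone: the C9 ketyl expels the C8 formate, a second electron gives enolate 8 and methanol protonates it; the resulting C8 configuration does not matter because C8 becomes sp2 in step 6.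

**Step 6**
Reactants: 9 11-nordriman-9-one
Product: 11 11-nordrim-8-en-9-yl triflate, via potassium enolate 10 (not isolated)
Conditions: KHMDS, THF, −78 → 0 °C; PhNTf2, −78 °C → rt
Reagents that add atoms: N-phenylbis(trifluoromethanesulfonimide), O=S(=O)(C(F)(F)F)N(c1ccccc1)S(=O)(=O)C(F)(F)F; KHMDS, [K+].C[Si](C)(C)[N-][Si](C)(C)C (potassium stays only in 10)
Why: Enolate O-sulfonylation: C10 is quaternary, so deprotonation can occur only at C8 and the single possible enolate 10 is trapped on oxygen by the triflimide, which fixes the tetrasubstituted C8=C9 alkene regiospecifically, as known for 2,2,6-trimethylcyclohexanone.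

**Step 7**
Reactants: 11 11-nordrim-8-en-9-yl triflate (first portion); 12 tributyl(vinyl)stannane
Product: 13 9-vinyl-11-nordrim-8-ene
Conditions: Pd2(dba)3 (cat.), AsPh3, LiCl, NMP, 60 °C; KF work-up
Reagents that add atoms: none
Why: Stille coupling: triphenylarsine, chloride and a polar solvent speed up the transmetalation that limits congested enol triflates such as 2,6,6-trimethylcyclohexenyl triflate, vinyl is the smallest sp2 group to be transferred, and ipso substitution leaves the C8=C9 alkene where it is.

**Step 8**
Reactants: 13 9-vinyl-11-nordrim-8-ene; 11 11-nordrim-8-en-9-yl triflate (second portion)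
Product: 15 1,2-bis[(4aS,8aS)-2,5,5,8a-tetramethyl-3,4,4a,5,6,7,8,8a-octahydronaphthalen-1-yl]ethane (target), via alkyl-9-BBN borane 14 (not isolated)
Conditions: 9-BBN, THF, 0 °C → rt; then 11, PdCl2(dppf) (cat.), AsPh3 (cat.), Cs2CO3, DMF/THF/H2O, 60 °C
Reagents that add atoms: 9-borabicyclo[3.3.1]nonane, B1C2CCCC1CCC2 (its boron stays only in 14; only its hydrogen reaches 15)
Why: 9-BBN adds to the only accessible π bond of 13, the monosubstituted C12=C11 vinyl group, with boron on terminal C11 (the tetrasubstituted C8′=C9′ bond, twisted out of conjugation by the C10′ and C8′ methyl groups, is inert) to give primary borane 14; base converts 14 into its borate, Pd(0) inserts into the C9–OTf bond of 11, the primary alkyl group passes to palladium and reductive elimination forms the C9(sp2)–C11(sp3) bond. The closest known reaction type is the one-flask hydroboration/B-alkyl Suzuki–Miyaura coupling of terminal alkenes with cyclic enol triflates, with palladium couplings of the equally congested 2,6,6-trimethylcyclohexenyl triflate as the steric model. No ring is closed and no stereocentre is created: C5, C10, C5′ and C10′ are spectators carried from 1, and because both partners descend from the same homochiral triflate only the C2-symmetric isomer, not a meso form, can arise. The step needs chemo- and regioselective hydroboration (secured by the mono- versus tetrasubstitution of the two alkenes of 13), reductive elimination ahead of β-hydride elimination (wide-bite-angle dppf with AsPh3), and retention of both alkene positions (ipso substitution at C9, and a basic medium that avoids acid-induced alkene migration or cation–olefin cyclisation across the 1,5-diene). In one operation two sp2 carbons become the ethano bridge, the second tetrasubstituted alkene is released from a C–O bond, C14 and C16 pieces become the C30 skeleton, and the synthesis ends.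

**Compound list**
1 | (+)-sclareolide, (3aR,5aS,9aS,9bR)-3a,6,6,9a-tetramethyldecahydronaphtho[2,1-b]furan-2(1H)-one | C[C@]12CCCC([C@@H]1CC[C@@]3([C@@H]2CC(=O)O3)C)(C)C | starting material
2 | sclareolide lactol (2-hydroxy analogue of 1, both anomers) | C[C@]12CCCC([C@@H]1CC[C@@]3([C@@H]2CC(O)O3)C)(C)C | intermediate
3 | lactol hypoiodite (O–I in place of the lactol O–H) | C[C@]12CCCC([C@@H]1CC[C@@]3([C@@H]2CC(OI)O3)C)(C)C | intermediate
4 | 11-iododriman-8α-yl formate, (1R,2R,4aS,8aS)-1-(iodomethyl)-2,5,5,8a-tetramethyldecahydronaphthalen-2-yl formate | C[C@]12CCCC([C@@H]1CC[C@@](OC=O)([C@@H]2CI)C)(C)C | intermediate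
5 | drim-9(11)-en-8α-yl formate, (2R,4aS,8aS)-2,5,5,8a-tetramethyl-1-methylidenedecahydronaphthalen-2-yl formate | C[C@]12CCCC([C@@H]1CC[C@@](OC=O)(C2=C)C)(C)C | intermediate
6 | primary ozonide of 5 (1,2,3-trioxolane spiro-fused at C9) | C[C@]12CCCC([C@@H]1CC[C@@](OC=O)(C23COOO3)C)(C)C | intermediate
7 | 9-oxo-11-nordriman-8α-yl formate, (2R,4aS,8aS)-2,5,5,8a-tetramethyl-1-oxodecahydronaphthalen-2-yl formate | C[C@]12CCCC([C@@H]1CC[C@@](OC=O)(C2=O)C)(C)C | intermediate
8 | diiodosamarium(III) enolate of 9 (C8=C9–O–SmI2) | CC1=C(O[Sm](I)I)[C@@]2(C)CCCC(C)(C)[C@@H]2CC1 | intermediate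
9 | 11-nordriman-9-one, (4aS,8aS)-2,5,5,8a-tetramethyloctahydronaphthalen-1(2H)-one, C8 (ring position 2) epimers | O=C1C(C)CC[C@H]2C(C)(C)CCC[C@]12C | intermediate
10 | potassium enolate of 9 (C8=C9–OK) | CC1=C([O-])[C@@]2(C)CCCC(C)(C)[C@@H]2CC1.[K+] | intermediate
11 | 11-nordrim-8-en-9-yl triflate, (4aS,8aS)-2,5,5,8a-tetramethyl-3,4,4a,5,6,7,8,8a-octahydronaphthalen-1-yl trifluoromethanesulfonate | CC1=C(OS(=O)(=O)C(F)(F)F)[C@@]2(C)CCCC(C)(C)[C@@H]2CC1 | intermediate
12 | tributyl(vinyl)stannane | C=C[Sn](CCCC)(CCCC)CCCC | starting material
13 | 9-vinyl-11-nordrim-8-ene, (4aS,8aS)-1-ethenyl-2,5,5,8a-tetramethyl-3,4,4a,5,6,7,8,8a-octahydronaphthalene | CC1=C(C=C)[C@@]2(C)CCCC(C)(C)[C@@H]2CC1 | intermediate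
14 | 9-[2-(11-nordrim-8-en-9-yl)ethyl]-9-borabicyclo[3.3.1]nonane | CC1=C(CCB3C4CCCC3CCC4)[C@@]2(C)CCCC(C)(C)[C@@H]2CC1 | intermediate
15 | 1,2-bis[(4aS,8aS)-2,5,5,8a-tetramethyl-3,4,4a,5,6,7,8,8a-octahydronaphthalen-1-yl]ethane (onocera-8,13-diene skeleton) | CC1=C(CCC2=C(C)CC[C@H]3C(C)(C)CCC[C@]23C)[C@@]2(C)CCCC(C)(C)[C@@H]2CC1 | target

**Step count**
Total step count: 8. Longest linear sequence: 8 (1 → 2 → 4 → 5 → 7 → 9 → 11 → 13 → 15; triflate 11 is split and enters steps 7 and 8).

**Steps most likely to fail**

Step 8. Oxidative addition and transmetalation at the C9 triflate, buried between C10 and the C8 methyl group, may be slow. Hydrolytic loss of the triflate, protodeboronation and β-hydride loss from the alkylpalladium could then outrun the coupling. The fallback leaves the boron/palladium manifold for an iron-catalysed Kumada-type coupling of a hard alkyl nucleophile.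
- It sets out from 13. Hydroboration with 9-BBN (through 14) and NaOH/H2O2 oxidation should give 2-(11-nordrim-8-en-9-yl)ethanol F1.
- Appel-type iodination (PPh3, imidazole, I2, CH2Cl2) should give 2-(11-nordrim-8-en-9-yl)ethyl iodide F2.
- Insertion of activated magnesium in Et2O should give 2-(11-nordrim-8-en-9-yl)ethylmagnesium iodide F3.
- F3 is added to 11 with Fe(acac)3 (cat.) in THF/NMP at −30 → 0 °C. Low-valent iron couples alkyl Grignard reagents with enol triflates quickly and without β-hydride problems. The fallback comes back to the route at 15.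

Step 7. Transfer of the vinyl group from tin to the crowded alkenylpalladium may be slow. At the temperature needed, reduction of the triflate or oligomerisation of the diene could compete. The fallback builds the diene by carbonyl addition and dehydration instead of cross-coupling.
- It sets out from 9. Vinylmagnesium bromide with CeCl3 (THF, −78 → 0 °C) should give the tertiary allylic alcohol 9-vinyl-11-nordriman-9-ol F4.
- Burgess dehydration (toluene, 50 °C) can remove a hydrogen only from C8, because C10 is quaternary. The fallback comes back to the route at 13.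

Step 4. The inner alkene carbon C9 lies between two fully substituted carbons (C8 and C10). The cycloaddition of ozone may therefore be diverted to oxygen-atom transfer (epoxidation) or stall before cleavage. The fallback uses a metal-oxo route.
- It sets out from 5. Upjohn dihydroxylation (OsO4 cat., NMO, acetone/H2O), which engages the alkene from its open CH2 terminus, should give 9,11-dihydroxydriman-8α-yl formate F5.
- Periodate glycol cleavage (NaIO4, THF/H2O) then comes back to the route at 7.

**Further compounds**
F1 | step 8 | 2-[(4aS,8aS)-2,5,5,8a-tetramethyl-3,4,4a,5,6,7,8,8a-octahydronaphthalen-1-yl]ethanol | CC1=C(CCO)[C@@]2(C)CCCC(C)(C)[C@@H]2CC1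
F2 | step 8 | (4aS,8aS)-1-(2-iodoethyl)-2,5,5,8a-tetramethyl-3,4,4a,5,6,7,8,8a-octahydronaphthalene | CC1=C(CCI)[C@@]2(C)CCCC(C)(C)[C@@H]2CC1
F3 | step 8 | 2-[(4aS,8aS)-2,5,5,8a-tetramethyl-3,4,4a,5,6,7,8,8a-octahydronaphthalen-1-yl]ethylmagnesium iodide | CC1=C(CC[Mg]I)[C@@]2(C)CCCC(C)(C)[C@@H]2CC1
F4 | step 7 | (4aS,8aS)-1-ethenyl-2,5,5,8a-tetramethyldecahydronaphthalen-1-ol (C8 and C9 unassigned) | C=CC1(O)C(C)CC[C@H]2C(C)(C)CCC[C@]12C
F5 | step 4 | (2R,4aS,8aS)-1-hydroxy-1-(hydroxymethyl)-2,5,5,8a-tetramethyldecahydronaphthalen-2-yl formate (C9 unassigned) | C[C@]12CCCC([C@@H]1CC[C@@](OC=O)(C2(O)CO)C)(C)C
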